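(All constants were set for the occasion, and the outcome is calculated.)

I read the flask at 20 min, and the question is how much X the X.D.X has given back by then.

| flask | D | X | remark | time |
|---|---|---|---|---|
| dawn | 0.20 M | 0.950 equiv | one stirred flow tank at steady state, fed with the mixture as stated, mean residence time 20 min |  |
| spring | 0.20 M | 0.950 equiv (fed, over 16.0 min) | all but X at the start; X goes in evenly over 16.0 min, the run ends at 20 min | 20 min |
| autumn | 0.20 M | 0.950 equiv | a closed flask charged with all of it at once and left for 20 min | 20 min |
| summer | 0.20 M (fed, over 16.0 min) | 0.950 equiv | all but D at the start; D goes in evenly over 16.0 min, the run ends at 20 min | 20 min |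

* the set-up with the highest amount of D.X at the outlet or at the end, in percent of the D put in ("none" if the first two lie within 2 percentage points) (dawn / spring / autumn / summer / none)
* amount of D.X at the outlet or at the end, in percent of the D put in, dawn
* amount of D.X at the outlet or at the end, in percent of the D put in, spring
* amount of D.X at the outlet or at the end, in percent of the D put in, autumn
* amount of D.X at the outlet or at the end, in percent of the D put in, summer

    X ⇌ Z (K1 = 14, k1 = 0.0256 min⁻¹)
    X + D.X ⇌ X.D.X, settled at all times (K2 = 155 L mol⁻¹)
    D + X → D.X (k3 = 15.4 L mol⁻¹ min⁻¹)

I write d for the fraction of the charged D left, f for the fraction standing as free D.X, and b for the fraction standing as X.D.X.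

Two extremes can be done in the head. With no binding at all, D meets X with a half-life of 0.24 min at the autumn charge, and D.X ends near the charge of X, 95.0%. With infinitely strong binding, each D.X takes a second X at once, so D.X counted stops at 47.5%, with d at 52.5%. I expect the real autumn flask to run up towards that floor first and then climb towards the ceiling.

The rate of the climb follows from step 2. At balance, free X is b/f divided by K2, so D falls by a fraction (b/f)/T per minute, where T is the store time, K2 over k3, 10.1 min. The pseudo-first-order life of D is therefore T·f/b, and the charged concentration cancels.

I leave out Z and take free X as small. With 5.00% as the excess of D, b is d minus that excess, and f follows from the balance. Integrating as if the floor stood at the start, I estimate that d reaches 20.0% at 16.4 min, sooner than the reading, so I commit to a little over 80.0% for autumn.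

Spring and summer finish feeding at 16.0 min, which leaves 4.00 min, less than one store time, so I put both below autumn. I make no figure for the dawn tank, and place it below autumn too.

The forecast, which says “It holds much of the X as X.D.X, which releases it only slowly, so the tail is slow.”, gives 62.5% for dawn, 70% for spring, 80% for autumn and 67% for summer, with autumn best.

The simulation gives 62.5%, 70.4%, 79.8% and 67.1% in that order, with autumn best.

In autumn, d still stands at 20.2% at 20.0 min, more than the 20.0% my clock put at 16.4 min. There X.D.X is 13.3% and D.X counted is 79.8%, so the life of D is 50.3 min, longer than the run, and at 200 min D.X stands at 92.0%. The neighbour flask with 0.570 equiv of X holds X.D.X at 2.19% and D.X at 54.0% at 20.0 min, which makes that life 238 min, longer than in autumn, with D at 46.0%.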